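**Retrosynthetic overview**

1. Target 24 is reached by neutral hydrogenolysis of its penta-O-benzyl ether 23; nothing else remains after the key step.
2. Ring C of the lower flavan-3,4-diol unit of 23 is disconnected at O1–C2 and at C4a–C4 in one operation, to bisphenol 15 (the complete upper unit carrying a 2-benzyloxyresorcinol ring at C4) and the cis-epoxy aldehyde 20. Forward, this is a titanium-mediated [3+3] annulation that makes two bonds, closes the ring and fixes C2, C3 and C4 of the lower unit.
3. Enabling feature: in the lower unit O1 and C4a are an ortho oxygen/carbon pair of pyrogallol ring A (C4a is the only unsubstituted position ortho to a phenol oxygen and is para to the C7 oxygen). The all-cis chain C4(OH)–C3(OH)–C2(aryl) has exactly the oxidation level of a cis-3-arylglycidaldehyde (C4 = CHO, C3–O–C2 = epoxide, C2 benzylic).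
4. 15 comes from Friedel–Crafts coupling of (2S)-flavan-4-ol 7 with the twofold-symmetric 2-(benzyloxy)resorcinol 14 (2,4-trans interflavan bond); 7 from asymmetric conjugate arylation of chromone 4; 20 from Jacobsen epoxidation of (Z)-cinnamate 18.
5. Order of ring formation: upper ring C (chromone, step 2; made chiral in step 3), interflavan C4–C6 bond (step 9), lower ring C last (step 13).

Key step: step 13

Assumption: the target is taken as drawn, (2S,4S) in the upper flavan unit (2,4-trans) and (2R,3R,4R) in the lower unit (2,3-cis-3,4-cis).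
Assumption: the catalyst antipodes named in steps 3 and 11 are those expected to give the stated configurations; the mirror-image catalyst is used if the sense of induction proves opposite.

**Route**

Step 1
Reactants: 1 2,3,4-trihydroxyacetophenone
Product: 2 1-[3,4-bis(benzyloxy)-2-hydroxyphenyl]ethan-1-one
Conditions: BnBr (2.05 equiv), K2CO3 (2.2 equiv), acetone, reflux
Reagents that add atoms: benzyl bromide, BrCc1ccccc1
Why: Williamson ether synthesis in which the 3- and 4-hydroxyls react while the 2-hydroxyl, hydrogen-bonded to the ketone and therefore the least nucleophilic, stays free for the ring closure of step 2.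

Step 2
Reactants: 2 1-[3,4-bis(benzyloxy)-2-hydroxyphenyl]ethan-1-one
Product: 4 7,8-bis(benzyloxy)-4H-chromen-4-one, via enaminone 3 (not isolated)
Conditions: Me2NCH(OMe)2, toluene, 100 °C; then AcOH, 80 °C
Reagents that add atoms: N,N-dimethylformamide dimethyl acetal, COC(OC)N(C)C
Why: Enaminone formation at the methyl ketone followed by acid-promoted conjugate addition of the free phenol and loss of dimethylamine (the standard enaminone route to chromones) closes ring C of the upper unit.

Step 3
Reactants: 4 7,8-bis(benzyloxy)-4H-chromen-4-one; 5 [4-(benzyloxy)phenyl]boronic acid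
Product: 6 (2S)-7,8-bis(benzyloxy)-2-[4-(benzyloxy)phenyl]chroman-4-one
Conditions: Pd(OCOCF3)2 (5 mol %), (R)-4-tert-butyl-2-(pyridin-2-yl)-4,5-dihydrooxazole (6 mol %), NH4PF6 (30 mol %), H2O (5 equiv), ClCH2CH2Cl, 60 °C
Reagents that add atoms: none
Why: Catalytic asymmetric conjugate addition of an arylboronic acid to a chromone with a cationic divalent palladium/pyridine-oxazoline catalyst, a known entry to flavanones, in which the chiral ligand decides which face of C2 accepts the aryl group and so sets the 2S centre.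

Step 4
Reactants: 6 (2S)-7,8-bis(benzyloxy)-2-[4-(benzyloxy)phenyl]chroman-4-one
Product: 7 (2S,4S)-7,8-bis(benzyloxy)-2-[4-(benzyloxy)phenyl]chroman-4-ol
Conditions: NaBH4, THF–MeOH, 0 °C
Reagents that add atoms: none
Why: Borohydride reduction of the flavanone, expected to give the 2,4-cis alcohol by axial hydride attack; the C4 configuration does not matter because this centre is ionised in step 9.

Step 5
Reactants: 8 resorcinol
Product: 9 1,3-bis(methoxymethoxy)benzene
Conditions: NaH (2.4 equiv), MeOCH2Cl (2.4 equiv), DMF, 0 °C to rt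
Reagents that add atoms: chloromethyl methyl ether, COCCl
Why: Double O-alkylation of the bis-phenoxide (acetal protection) installs the two methoxymethyl ethers that direct the metalation of step 6.

Step 6
Reactants: 9 1,3-bis(methoxymethoxy)benzene
Product: 12 2,6-bis(methoxymethoxy)phenol, via aryllithium 10 (not isolated), via lithium aryltrimethoxyborate 11 (not isolated)
Conditions: n-BuLi (1.1 equiv), THF, 0 °C; B(OMe)3, −78 °C to rt; then AcOH, 30% aq. H2O2, 0 °C to rt
Reagents that add atoms: hydrogen peroxide, OO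
Why: Directed ortho-metalation at the position flanked by both methoxymethoxy groups, borylation and peroxide oxidation of the carbon–boron bond introduce the central oxygen regiospecifically.

Step 7
Reactants: 12 2,6-bis(methoxymethoxy)phenol
Product: 13 2-(benzyloxy)-1,3-bis(methoxymethoxy)benzene
Conditions: BnBr (1.2 equiv), K2CO3, DMF, 50 °C
Reagents that add atoms: benzyl bromide, BrCc1ccccc1
Why: Williamson ether synthesis on the only free phenol.

Step 8
Reactants: 13 2-(benzyloxy)-1,3-bis(methoxymethoxy)benzene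
Product: 14 2-(benzyloxy)benzene-1,3-diol
Conditions: HCl (cat., from AcCl), MeOH, 40 °C
Reagents that add atoms: none
Why: Acid-catalysed transacetalisation to methanol removes both methoxymethyl groups while the benzyl aryl ether is stable, giving a twofold-symmetric resorcinol whose only activated carbons (C4 and C6) are equivalent.

Step 9
Reactants: 7 (2S,4S)-7,8-bis(benzyloxy)-2-[4-(benzyloxy)phenyl]chroman-4-ol; 14 2-(benzyloxy)benzene-1,3-diol
Product: 15 4-{(2S,4S)-7,8-bis(benzyloxy)-2-[4-(benzyloxy)phenyl]chroman-4-yl}-2-(benzyloxy)benzene-1,3-diol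
Conditions: 14 (4 equiv), BF3·OEt2 (0.3 equiv), CH2Cl2–THF (5:1), −20 to 0 °C
Reagents that add atoms: none
Why: Friedel–Crafts alkylation (the interflavan coupling of proanthocyanidin chemistry): the C4 alcohol ionises to a cation stabilised by the para 7-benzyloxy group and the ring oxygen, the symmetric resorcinol can only react through its equivalent C4/C6 positions, and stereoelectronically preferred axial attack on the half-chair cation anti to the equatorial 2-aryl group should favour the 2,4-trans (4S) isomer, with excess nucleophile suppressing double alkylation and any cis isomer removed by chromatography.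

Step 10
Reactants: 16 4-(benzyloxy)benzaldehyde; 17 methyl 2-[bis(2,2,2-trifluoroethoxy)phosphoryl]acetate
Product: 18 methyl (Z)-3-[4-(benzyloxy)phenyl]prop-2-enoate
Conditions: KN(SiMe3)2, 18-crown-6, THF, −78 °C
Reagents that add atoms: none
Why: Still–Gennari variant of the Horner–Wadsworth–Emmons olefination, in which the electron-poor phosphonate under dissociating conditions gives the kinetic (Z)-enoate.

Step 11
Reactants: 18 methyl (Z)-3-[4-(benzyloxy)phenyl]prop-2-enoate
Product: 19 methyl (2S,3S)-3-[4-(benzyloxy)phenyl]oxirane-2-carboxylate (cis)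
Conditions: chloro[(S,S)-N,N'-bis(3,5-di-tert-butylsalicylidene)cyclohexane-1,2-diaminato]manganese (5 mol %), 4-phenylpyridine N-oxide (0.25 equiv), aq. NaOCl (pH 11.3), CH2Cl2, 0–4 °C
Reagents that add atoms: sodium hypochlorite, [Na+].[O-]Cl
Why: Jacobsen–Katsuki epoxidation, for which cis-cinnamate esters are established substrates: the oxo species formed from the trivalent manganese salen complex transfers oxygen to one enantioface of the cis-alkene and, with the N-oxide additive limiting bond rotation in the intermediate, should give the cis-(2S,3S) epoxide and so set both epoxide centres.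

Step 12
Reactants: 19 methyl (2S,3S)-3-[4-(benzyloxy)phenyl]oxirane-2-carboxylate
Product: 20 (2S,3S)-3-[4-(benzyloxy)phenyl]oxirane-2-carbaldehyde (cis)
Conditions: i-Bu2AlH (1.05 equiv), toluene–CH2Cl2, −78 °C; MeOH quench, aq. KNaC4H4O6; crude aldehyde used at once
Reagents that add atoms: none
Why: Partial reduction of an alpha-oxygenated ester with i-Bu2AlH at low temperature, where the aluminium hemiacetal persists until the quench so that the aldehyde is released without touching either stereocentre and is used immediately to avoid epimerisation at the alpha-carbon.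

Step 13
Reactants: 15 4-{(2S,4S)-7,8-bis(benzyloxy)-2-[4-(benzyloxy)phenyl]chroman-4-yl}-2-(benzyloxy)benzene-1,3-diol; 20 (2S,3S)-3-[4-(benzyloxy)phenyl]oxirane-2-carbaldehyde
Product: 23 (2R,3R,4R)-8-(benzyloxy)-2-[4-(benzyloxy)phenyl]-6-{(2S,4S)-7,8-bis(benzyloxy)-2-[4-(benzyloxy)phenyl]chroman-4-yl}chromane-3,4,7-triol, via titanium bis-phenoxide 21 (not isolated), via epoxy-alcohol adduct 22 (not isolated)
Conditions: Ti(OiPr)4 (2.1 equiv), toluene, rt, i-PrOH removed with toluene under reduced pressure; 20 (1.2 equiv), toluene, 0 °C to rt, then 45 °C; aq. KNaC4H4O6 work-up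
Reagents that add atoms: none
Why: Proposed new method: the titanium bis-phenoxide 21 binds the aldehyde of 20 at the titanium on the future O1 and delivers it through a six-membered cyclic transition state to the adjacent ring carbon (the future C4a), giving the titanium alkoxide of epoxy alcohol 22, which as a 2,3-epoxy-alcohol titanate activates its own epoxide so that the tethered phenoxide oxygen opens it at the distal benzylic carbon (the future C2). The closest known reaction types are the ortho-specific hydroxyalkylation of titanium and magnesium phenoxides with aldehydes (alpha-alkoxy aldehydes included), the Ti(OiPr)4-mediated C-3-selective opening of 2,3-epoxy alcohols, and the 6-endo epoxide–phenol cyclisation used for flavan-3-ols; their fusion into one [3+3] annulation with an epoxy aldehyde is the new element. The one ring formed, ring C of the lower unit, is closed in the 6-endo-tet mode. C3 is carried unchanged from the epoxide, C2 is set by inversion at the benzylic epoxide carbon (cis-epoxide, hence 2,3-cis), and C4 is set by Felkin–Anh (non-chelated) addition anti to the epoxide C–O bond, the sense expected for titanium phenoxides with alpha-oxygenated aldehydes, which gives the 3,4-cis diol. The step needs ortho-regioselectivity, secured because the future C4a is the only unsubstituted position ortho to either phenoxide (and is para to the other), and 6-endo over 5-exo opening with clean inversion, secured by the aryl group on the distal epoxide carbon, the titanium chelate of the epoxy alkoxide and the proximity of the phenoxide.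

Step 14
Reactants: 23 (2R,3R,4R)-8-(benzyloxy)-2-[4-(benzyloxy)phenyl]-6-{(2S,4S)-7,8-bis(benzyloxy)-2-[4-(benzyloxy)phenyl]chroman-4-yl}chromane-3,4,7-triol
Product: 24 (2R,3R,4R)-6-[(2S,4S)-7,8-dihydroxy-2-(4-hydroxyphenyl)chroman-4-yl]-2-(4-hydroxyphenyl)chromane-3,4,7,8-tetrol (CNP0209379.1)
Conditions: H2 (1 atm), Pd(OH)2/C, THF–MeOH (1:1), rt; filtered and concentrated under argon
Reagents that add atoms: none
Why: Hydrogenolysis of the five benzyl aryl ethers under neutral conditions touches no stereocentre, and the benzylic 4-hydroxyl and the two benzylic ring ethers are expected to survive because, without acid, they are cleaved much more slowly than O-benzyl groups.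

**Compound list**

1 | 2,3,4-trihydroxyacetophenone | CC(=O)c1ccc(O)c(O)c1O | starting material
2 | 1-[3,4-bis(benzyloxy)-2-hydroxyphenyl]ethan-1-one | CC(=O)c1ccc(OCc2ccccc2)c(OCc2ccccc2)c1O | intermediate
3 | (E)-1-[3,4-bis(benzyloxy)-2-hydroxyphenyl]-3-(dimethylamino)prop-2-en-1-one | CN(C)/C=C/C(=O)c1ccc(OCc2ccccc2)c(OCc2ccccc2)c1O | intermediate (not isolated)
4 | 7,8-bis(benzyloxy)-4H-chromen-4-one | O=c1ccoc2c(OCc3ccccc3)c(OCc3ccccc3)ccc12 | intermediate
5 | [4-(benzyloxy)phenyl]boronic acid | OB(O)c1ccc(OCc2ccccc2)cc1 | starting material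
6 | (2S)-7,8-bis(benzyloxy)-2-[4-(benzyloxy)phenyl]chroman-4-one | O=C1C[C@@H](c2ccc(OCc3ccccc3)cc2)Oc2c(OCc3ccccc3)c(OCc3ccccc3)ccc12 | intermediate
7 | (2S,4S)-7,8-bis(benzyloxy)-2-[4-(benzyloxy)phenyl]chroman-4-ol (2,4-cis) | O[C@H]1C[C@@H](c2ccc(OCc3ccccc3)cc2)Oc2c(OCc3ccccc3)c(OCc3ccccc3)ccc12 | intermediate
8 | resorcinol (benzene-1,3-diol) | Oc1cccc(O)c1 | starting material
9 | 1,3-bis(methoxymethoxy)benzene | COCOc1cccc(OCOC)c1 | intermediate
10 | [2,6-bis(methoxymethoxy)phenyl]lithium | [Li]c1c(OCOC)cccc1OCOC | intermediate (not isolated)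
11 | lithium [2,6-bis(methoxymethoxy)phenyl]trimethoxyborate | [Li+].COCOc1cccc(OCOC)c1[B-](OC)(OC)OC | intermediate (not isolated)
12 | 2,6-bis(methoxymethoxy)phenol | COCOc1cccc(OCOC)c1O | intermediate
13 | 2-(benzyloxy)-1,3-bis(methoxymethoxy)benzene | COCOc1cccc(OCOC)c1OCc1ccccc1 | intermediate
14 | 2-(benzyloxy)benzene-1,3-diol | Oc1cccc(O)c1OCc1ccccc1 | intermediate
15 | 4-{(2S,4S)-7,8-bis(benzyloxy)-2-[4-(benzyloxy)phenyl]chroman-4-yl}-2-(benzyloxy)benzene-1,3-diol (2,4-trans) | O(Cc1ccccc1)c1ccc(cc1)[C@@H]1C[C@@H](c2ccc(O)c(OCc3ccccc3)c2O)c2ccc(OCc3ccccc3)c(OCc3ccccc3)c2O1 | intermediate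
16 | 4-(benzyloxy)benzaldehyde | O=Cc1ccc(OCc2ccccc2)cc1 | starting material
17 | methyl 2-[bis(2,2,2-trifluoroethoxy)phosphoryl]acetate | COC(=O)CP(=O)(OCC(F)(F)F)OCC(F)(F)F | starting material
18 | methyl (Z)-3-[4-(benzyloxy)phenyl]prop-2-enoate | COC(=O)/C=C\c1ccc(OCc2ccccc2)cc1 | intermediate
19 | methyl (2S,3S)-3-[4-(benzyloxy)phenyl]oxirane-2-carboxylate (cis) | COC(=O)[C@H]1O[C@H]1c1ccc(OCc2ccccc2)cc1 | intermediate
20 | (2S,3S)-3-[4-(benzyloxy)phenyl]oxirane-2-carbaldehyde (cis) | O=C[C@H]1O[C@H]1c1ccc(OCc2ccccc2)cc1 | intermediate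
21 | O,O'-bis(triisopropoxytitanium) bis-phenoxide of 15 | O(Cc1ccccc1)c1ccc(cc1)[C@@H]1C[C@@H](c2ccc(O[Ti](OC(C)C)(OC(C)C)OC(C)C)c(OCc3ccccc3)c2O[Ti](OC(C)C)(OC(C)C)OC(C)C)c2ccc(OCc3ccccc3)c(OCc3ccccc3)c2O1 | intermediate (not isolated)
22 | 4-{(2S,4S)-7,8-bis(benzyloxy)-2-[4-(benzyloxy)phenyl]chroman-4-yl}-2-(benzyloxy)-6-{(R)-hydroxy[(2R,3S)-3-[4-(benzyloxy)phenyl]oxiran-2-yl]methyl}benzene-1,3-diol (drawn as the free phenol and alcohol; titanium-bound in the flask) | O(Cc1ccccc1)c1ccc(cc1)[C@@H]1C[C@@H](c2cc([C@@H](O)[C@H]3O[C@H]3c3ccc(OCc4ccccc4)cc3)c(O)c(OCc3ccccc3)c2O)c2ccc(OCc3ccccc3)c(OCc3ccccc3)c2O1 | intermediate (not isolated)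
23 | (2R,3R,4R)-8-(benzyloxy)-2-[4-(benzyloxy)phenyl]-6-{(2S,4S)-7,8-bis(benzyloxy)-2-[4-(benzyloxy)phenyl]chroman-4-yl}chromane-3,4,7-triol | O(Cc1ccccc1)c1ccc(cc1)[C@@H]1C[C@@H](c2cc3c(c(OCc4ccccc4)c2O)O[C@H](c2ccc(OCc4ccccc4)cc2)[C@H](O)[C@@H]3O)c2ccc(OCc3ccccc3)c(OCc3ccccc3)c2O1 | intermediate
24 | (2R,3R,4R)-6-[(2S,4S)-7,8-dihydroxy-2-(4-hydroxyphenyl)chroman-4-yl]-2-(4-hydroxyphenyl)chromane-3,4,7,8-tetrol (CNP0209379.1) | Oc1ccc([C@@H]2C[C@@H](c3cc4c(c(O)c3O)O[C@H](c3ccc(O)cc3)[C@H](O)[C@@H]4O)c3ccc(O)c(O)c3O2)cc1 | target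

**Step count**

Total step count: 14. Longest linear sequence: 7 steps (1, 2, 3, 4, 9, 13, 14; the branch 5, 6, 7, 8, 9, 13, 14 is equally long).

**Steps most likely to fail**

1. Step 13 (Proposed new method). What may go wrong: the carbon–carbon bond formation may stall on the hindered bis-phenoxide or lose Felkin control; the epoxide may open in the 5-exo sense or with loss of configuration through ionisation at the electron-rich benzylic carbon; or the new benzylic alkoxide, para to a titanium phenoxide, may ionise and epimerise. Fallback with known reactions only, setting out from 15 and coming back at 23: 15 is brominated with N-bromosuccinimide (CH2Cl2, −40 °C) at the one position activated by both phenols to give 4-{(2S,4S)-7,8-bis(benzyloxy)-2-[4-(benzyloxy)phenyl]chroman-4-yl}-2-(benzyloxy)-6-bromobenzene-1,3-diol F1. Deprotonation of both phenols and bromine–lithium exchange (n-BuLi, 3.2 equiv, THF, −78 °C) give the lithiated dilithium bis-phenoxide F2, which adds to aldehyde 20 in the Felkin–Anh sense usual for cis-epoxy aldehydes. The epoxy alcohol 22 is then isolated and closed to 23 by the acid-catalysed 6-endo epoxide–phenol cyclisation of flavan-3-ol synthesis (camphorsulfonic acid, CH2Cl2, 0 °C).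

2. Step 11. What may go wrong: loss of the cis geometry by bond rotation in the stepwise oxygen transfer, favoured by the electron-rich aryl group, and only moderate enantioface selection. Fallback, setting out from 18 and coming back at 20: ester 18 is reduced with i-Bu2AlH (2.2 equiv, CH2Cl2, −78 °C) to (Z)-3-[4-(benzyloxy)phenyl]prop-2-en-1-ol F3. Sharpless asymmetric epoxidation (Ti(OiPr)4, D-(−)-diisopropyl tartrate, t-BuOOH, 4 Å molecular sieves, CH2Cl2, −20 °C), a concerted hydroxyl-directed oxygen transfer that cannot scramble the alkene geometry, gives [(2R,3S)-3-[4-(benzyloxy)phenyl]oxiran-2-yl]methanol F4. Buffered Dess–Martin oxidation (NaHCO3, CH2Cl2, 0 °C) gives 20; this also bypasses step 12.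

3. Step 9. What may go wrong: poor facial selectivity at C4 of the cation, a second alkylation of the still-activated product, or acid-induced opening of the pyran ring at C2. Fallback, setting out from 13 and coming back at 15, in which both centres are set by reagent control:
   - Directed ortho-metalation of 13 (n-BuLi, THF, 0 °C) gives [3-(benzyloxy)-2,4-bis(methoxymethoxy)phenyl]lithium F5; B(OiPr)3 and aqueous NH4Cl convert it to [3-(benzyloxy)-2,4-bis(methoxymethoxy)phenyl]boronic acid F6.
   - Commercial 7,8-dihydroxycoumarin is benzylated (BnBr, K2CO3) to 7,8-bis(benzyloxy)-2H-chromen-2-one F7.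
   - Rhodium-catalysed asymmetric 1,4-addition of F6 to F7 (Rh(acac)(C2H4)2, the SEGPHOS antipode that gives 4S, dioxane–H2O, 60 °C) gives (4S)-7,8-bis(benzyloxy)-4-[3-(benzyloxy)-2,4-bis(methoxymethoxy)phenyl]chroman-2-one F8.
   - Lactone opening with MeNH(OMe)·HCl and AlMe3 gives (3R)-3-[3,4-bis(benzyloxy)-2-hydroxyphenyl]-3-[3-(benzyloxy)-2,4-bis(methoxymethoxy)phenyl]-N-methoxy-N-methylpropanamide F9.
   - 4-(Benzyloxy)phenylmagnesium bromide (3 equiv, THF, 0 °C) gives (3R)-3-[3,4-bis(benzyloxy)-2-hydroxyphenyl]-3-[3-(benzyloxy)-2,4-bis(methoxymethoxy)phenyl]-1-[4-(benzyloxy)phenyl]propan-1-one F10.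
   - Corey–Bakshi–Shibata reduction ((S)-methyl oxazaborolidine, BH3·SMe2) gives (1R,3R)-3-[3,4-bis(benzyloxy)-2-hydroxyphenyl]-3-[3-(benzyloxy)-2,4-bis(methoxymethoxy)phenyl]-1-[4-(benzyloxy)phenyl]propan-1-ol F11.
   - Mitsunobu cyclisation (PPh3, diisopropyl azodicarboxylate, THF, 0 °C), with inversion at the carbinol and with only the upper phenol free, gives (2S,4R)-7,8-bis(benzyloxy)-4-[3-(benzyloxy)-2,4-bis(methoxymethoxy)phenyl]-2-[4-(benzyloxy)phenyl]chromane F12 (same spatial arrangement as 15; the descriptor changes with the protecting groups).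
   - HCl in MeOH (40 °C) removes the methoxymethyl groups to give 15.

**Further compounds**

F1 | step 13 | 4-{(2S,4S)-7,8-bis(benzyloxy)-2-[4-(benzyloxy)phenyl]chroman-4-yl}-2-(benzyloxy)-6-bromobenzene-1,3-diol | O(Cc1ccccc1)c1ccc(cc1)[C@@H]1C[C@@H](c2cc(Br)c(O)c(OCc3ccccc3)c2O)c2ccc(OCc3ccccc3)c(OCc3ccccc3)c2O1
F2 | step 13 | lithiated dilithium bis-phenoxide from F1 | O(Cc1ccccc1)c1ccc(cc1)[C@@H]1C[C@@H](c2cc([Li])c(O[Li])c(OCc3ccccc3)c2O[Li])c2ccc(OCc3ccccc3)c(OCc3ccccc3)c2O1
F3 | step 11 | (Z)-3-[4-(benzyloxy)phenyl]prop-2-en-1-ol | OC/C=C\c1ccc(OCc2ccccc2)cc1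
F4 | step 11 | [(2R,3S)-3-[4-(benzyloxy)phenyl]oxiran-2-yl]methanol | OC[C@H]1O[C@H]1c1ccc(OCc2ccccc2)cc1
F5 | step 9 | [3-(benzyloxy)-2,4-bis(methoxymethoxy)phenyl]lithium | COCOc1ccc([Li])c(OCOC)c1OCc1ccccc1
F6 | step 9 | [3-(benzyloxy)-2,4-bis(methoxymethoxy)phenyl]boronic acid | COCOc1ccc(B(O)O)c(OCOC)c1OCc1ccccc1
F7 | step 9 | 7,8-bis(benzyloxy)-2H-chromen-2-one | O=c1ccc2ccc(OCc3ccccc3)c(OCc3ccccc3)c2o1
F8 | step 9 | (4S)-7,8-bis(benzyloxy)-4-[3-(benzyloxy)-2,4-bis(methoxymethoxy)phenyl]chroman-2-one | O=C1C[C@@H](c2ccc(OCOC)c(OCc3ccccc3)c2OCOC)c2ccc(OCc3ccccc3)c(OCc3ccccc3)c2O1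
F9 | step 9 | (3R)-3-[3,4-bis(benzyloxy)-2-hydroxyphenyl]-3-[3-(benzyloxy)-2,4-bis(methoxymethoxy)phenyl]-N-methoxy-N-methylpropanamide | CON(C)C(=O)C[C@@H](c1ccc(OCOC)c(OCc2ccccc2)c1OCOC)c1ccc(OCc2ccccc2)c(OCc2ccccc2)c1O
F10 | step 9 | (3R)-3-[3,4-bis(benzyloxy)-2-hydroxyphenyl]-3-[3-(benzyloxy)-2,4-bis(methoxymethoxy)phenyl]-1-[4-(benzyloxy)phenyl]propan-1-one | O=C(C[C@@H](c1ccc(OCOC)c(OCc2ccccc2)c1OCOC)c1ccc(OCc2ccccc2)c(OCc2ccccc2)c1O)c1ccc(OCc2ccccc2)cc1
F11 | step 9 | (1R,3R)-3-[3,4-bis(benzyloxy)-2-hydroxyphenyl]-3-[3-(benzyloxy)-2,4-bis(methoxymethoxy)phenyl]-1-[4-(benzyloxy)phenyl]propan-1-ol | O[C@H](C[C@@H](c1ccc(OCOC)c(OCc2ccccc2)c1OCOC)c1ccc(OCc2ccccc2)c(OCc2ccccc2)c1O)c1ccc(OCc2ccccc2)cc1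
F12 | step 9 | (2S,4R)-7,8-bis(benzyloxy)-4-[3-(benzyloxy)-2,4-bis(methoxymethoxy)phenyl]-2-[4-(benzyloxy)phenyl]chromane | O(Cc1ccccc1)c1ccc(cc1)[C@@H]1C[C@@H](c2ccc(OCOC)c(OCc3ccccc3)c2OCOC)c2ccc(OCc3ccccc3)c(OCc3ccccc3)c2O1
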